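**Retrosynthetic overview**

1. Hansforester A (18) comes from its hexabenzyl ether 17 by one global hydrogenolysis. No ring is formed anywhere in the route: all three benzene rings are bought (one bromoresorcinol ether used twice, methyl orsellinate once).
2. 17 is cut at the bond between C1 of the central resorcylate ring and its ester carbonyl, giving aryl iodide 14, CO and secondary alcohol 8. A Pd-catalysed three-component alkoxycarbonylation makes this aryl–C(=O) bond and the adjoining C(=O)–O bond in one operation.
3. Enabling feature: the ester carbon sits on C1 of the central 2,4-dihydroxy-6-alkylbenzene ring, para to O-4 and ortho to O-2. This is the most nucleophilic CH of a 3,5-dioxygenated alkylbenzene, so iodine enters there selectively and the aryl–C(=O)–O triad maps onto ArI/CO/ROH. In addition, the unit (R)-1-(3,5-dihydroxyphenyl)propan-2-yl (R)-3-hydroxybutanoate occurs twice, so one monomer (8) supplies both halves.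
4. 14 comes from 8 by iodination and O-acylation with 2,4-bis(benzyloxy)-6-methylbenzoyl chloride. 8 comes from an aryl Grignard reagent and (R)-propylene oxide, followed by acetoacetylation and Noyori hydrogenation.

Key step: step 8

Assumption: 1,3-bis(benzyloxy)-5-bromobenzene is taken as a purchasable arene (otherwise it is one O-benzylation from 5-bromoresorcinol); benzyl is used on all six phenols because hydrogenolysis is the one deprotection that leaves the four ester links untouched.

**Route**

Step 1
Reactants: 1 1,3-bis(benzyloxy)-5-bromobenzene; 2 (R)-2-methyloxirane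
Product: 4 (2R)-1-[3,5-bis(benzyloxy)phenyl]propan-2-ol, via arylmagnesium bromide 3 (not isolated)
Conditions: Mg, THF, reflux; then CuI (10 mol%), 2, −30 → 0 °C; 1 M HCl work-up
Reagents that add atoms: none
Why: Copper-catalysed Grignard opening of a terminal epoxide by SN2 attack at the unsubstituted carbon, which does not touch the C–O stereocentre of (R)-propylene oxide and should therefore give the (R)-carbinol.

Step 2
Reactants: 4 (2R)-1-[3,5-bis(benzyloxy)phenyl]propan-2-ol; 5 2,2,6-trimethyl-4H-1,3-dioxin-4-one
Product: 7 (2R)-1-[3,5-bis(benzyloxy)phenyl]propan-2-yl 3-oxobutanoate, via acetylketene 6 (not isolated)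
Conditions: toluene, 110 °C, acetone distilled off
Reagents that add atoms: none
Why: Thermal retro-[4+2] cleavage of the dioxinone releases acetylketene, which the secondary alcohol should trap as its acetoacetate (acetoacetylation) without touching the carbinol centre.

Step 3
Reactants: 7 (2R)-1-[3,5-bis(benzyloxy)phenyl]propan-2-yl 3-oxobutanoate
Product: 8 (2R)-1-[3,5-bis(benzyloxy)phenyl]propan-2-yl (3R)-3-hydroxybutanoate
Conditions: H2 (10 atm), [RuCl2((R)-BINAP)]2·NEt3 (1 mol% Ru), EtOH/CH2Cl2, 50 °C
Reagents that add atoms: none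
Why: Noyori asymmetric hydrogenation of a β-keto ester, in which the chelated Ru–(R)-BINAP catalyst should deliver hydride to one ketone face and set the (R)-3-hydroxy centre under catalyst control, with the remote carbinol ester centre and the benzyl ethers as spectators.

Step 4
Reactants: 8 (2R)-1-[3,5-bis(benzyloxy)phenyl]propan-2-yl (3R)-3-hydroxybutanoate
Product: 9 (2R)-1-[3,5-bis(benzyloxy)-2-iodophenyl]propan-2-yl (3R)-3-hydroxybutanoate
Conditions: NIS (1.05 equiv), MeCN, 0 °C → rt, dark
Reagents that add atoms: N-iodosuccinimide, O=C1CCC(=O)N1I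
Why: Electrophilic aromatic iodination should occur at the homotopic C2/C6 position (para to one benzyloxy group, ortho to the other), because the C4 position between the two benzyloxy groups is shielded and the free secondary hydroxyl is inert to NIS.

Step 5
Reactants: 10 methyl 2,4-dihydroxy-6-methylbenzoate
Product: 11 methyl 2,4-bis(benzyloxy)-6-methylbenzoate
Conditions: BnBr (2.5 equiv), K2CO3, DMF, 60 °C
Reagents that add atoms: benzyl bromide, BrCc1ccccc1
Why: Williamson ether synthesis on both phenols, with gentle heating in DMF to bring the hydrogen-bonded ortho phenol to reaction.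

Step 6
Reactants: 11 methyl 2,4-bis(benzyloxy)-6-methylbenzoate
Product: 12 2,4-bis(benzyloxy)-6-methylbenzoic acid
Conditions: KOH, DMSO/H2O, 90 °C; then 1 M HCl
Reagents that add atoms: potassium hydroxide, [K+].[OH-]
Why: Forcing saponification of a hindered methyl benzoate, to which aryl benzyl ethers are stable.

Step 7
Reactants: 12 2,4-bis(benzyloxy)-6-methylbenzoic acid; 9 (2R)-1-[3,5-bis(benzyloxy)-2-iodophenyl]propan-2-yl (3R)-3-hydroxybutanoate
Product: 14 (2R)-1-[3,5-bis(benzyloxy)-2-iodophenyl]propan-2-yl (3R)-3-{[2,4-bis(benzyloxy)-6-methylbenzoyl]oxy}butanoate, via aroyl chloride 13 (not isolated)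
Conditions: (COCl)2, DMF (cat.), CH2Cl2, 0 °C → rt, evaporate; then 9, Et3N, DMAP, CH2Cl2, 0 °C → rt
Reagents that add atoms: none
Why: DMAP-catalysed acylation of the secondary hydroxyl by the acid chloride (nucleophilic acyl substitution), which does not break the carbinol C–O bond and so retains the (R) configuration, while the aryl iodide is inert.

Step 8
Reactants: 14 (2R)-1-[3,5-bis(benzyloxy)-2-iodophenyl]propan-2-yl (3R)-3-{[2,4-bis(benzyloxy)-6-methylbenzoyl]oxy}butanoate; 8 (2R)-1-[3,5-bis(benzyloxy)phenyl]propan-2-yl (3R)-3-hydroxybutanoate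
Product: 17 hexa-O-benzyl hansforester A, via arylpalladium iodide 15 (not isolated), via aroylpalladium iodide 16 (not isolated)
Conditions: CO (3 bar), Pd(OAc)2 (10 mol%), Xantphos (12 mol%), iPr2NEt (2 equiv), DMAP (0.3 equiv), 8 (1.3 equiv), toluene, 80 °C
Reagents that add atoms: carbon monoxide, [C-]#[O+]
Why: Pd(0)/Xantphos adds oxidatively into the single C–I bond of 14 (15), CO then undergoes migratory insertion and thereby forms the bond between C1 of the central ring and the new ester carbonyl (16), and the only free hydroxyl present, the (R)-carbinol of 8, cleaves the acyl–palladium bond with DMAP as acyl-transfer relay while iPr2NEt takes up HI and returns Pd(0). The closest known reaction type is the Pd-catalysed alkoxycarbonylation of aryl iodides with secondary alcohols, which is established for doubly ortho-substituted resorcinol-derived iodides as a way to resorcylate esters. No ring is closed and no stereocentre is created; the carbinol C–O bond of 8 is never broken, so its (R) configuration is retained, and the other three centres are spectators. The step needs chemoselectivity and site fidelity: the carbonyl can only enter where iodine sits, every phenol is benzylated and every other hydroxyl is already acylated so a single nucleophile competes, CO pressure favours insertion over direct C–O coupling or β-hydride reduction of the aryl iodide, and a hindered tertiary amine at 80 °C should be too weak to cause E1cB loss of the β-acyloxy groups. In this one operation the two halves are joined through a one-carbon linchpin and the full protected skeleton of the target is complete.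

Step 9
Reactants: 17 hexa-O-benzyl hansforester A
Product: 18 hansforester A
Conditions: H2 (1 atm), 10% Pd/C, EtOAc/EtOH, rt
Reagents that add atoms: none
Why: Catalytic hydrogenolysis should cleave the six aryl benzyl ethers, while the four ester links (none benzylic at oxygen) and the four stereocentres are not affected.

**Compound list**

1 | 1,3-bis(benzyloxy)-5-bromobenzene | Brc1cc(OCc2ccccc2)cc(OCc2ccccc2)c1 | starting material
2 | (R)-2-methyloxirane ((R)-propylene oxide) | C[C@@H]1CO1 | starting material
3 | [3,5-bis(benzyloxy)phenyl]magnesium bromide | Br[Mg]c1cc(OCc2ccccc2)cc(OCc2ccccc2)c1 | intermediate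
4 | (2R)-1-[3,5-bis(benzyloxy)phenyl]propan-2-ol | C[C@@H](O)Cc1cc(OCc2ccccc2)cc(OCc2ccccc2)c1 | intermediate
5 | 2,2,6-trimethyl-4H-1,3-dioxin-4-one | CC1=CC(=O)OC(C)(C)O1 | starting material
6 | acetylketene | CC(=O)C=C=O | intermediate
7 | (2R)-1-[3,5-bis(benzyloxy)phenyl]propan-2-yl 3-oxobutanoate | CC(=O)CC(=O)O[C@H](C)Cc1cc(OCc2ccccc2)cc(OCc2ccccc2)c1 | intermediate
8 | (2R)-1-[3,5-bis(benzyloxy)phenyl]propan-2-yl (3R)-3-hydroxybutanoate (monomer) | C[C@@H](O)CC(=O)O[C@H](C)Cc1cc(OCc2ccccc2)cc(OCc2ccccc2)c1 | intermediate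
9 | (2R)-1-[3,5-bis(benzyloxy)-2-iodophenyl]propan-2-yl (3R)-3-hydroxybutanoate | C[C@@H](O)CC(=O)O[C@H](C)Cc1cc(OCc2ccccc2)cc(OCc2ccccc2)c1I | intermediate
10 | methyl 2,4-dihydroxy-6-methylbenzoate (methyl orsellinate) | Cc1cc(O)cc(O)c1C(=O)OC | starting material
11 | methyl 2,4-bis(benzyloxy)-6-methylbenzoate | Cc1cc(OCc2ccccc2)cc(OCc2ccccc2)c1C(=O)OC | intermediate
12 | 2,4-bis(benzyloxy)-6-methylbenzoic acid | Cc1cc(OCc2ccccc2)cc(OCc2ccccc2)c1C(=O)O | intermediate
13 | 2,4-bis(benzyloxy)-6-methylbenzoyl chloride | Cc1cc(OCc2ccccc2)cc(OCc2ccccc2)c1C(=O)Cl | intermediate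
14 | (2R)-1-[3,5-bis(benzyloxy)-2-iodophenyl]propan-2-yl (3R)-3-{[2,4-bis(benzyloxy)-6-methylbenzoyl]oxy}butanoate | Cc1cc(OCc2ccccc2)cc(OCc2ccccc2)c1C(=O)O[C@H](C)CC(=O)O[C@H](C)Cc1cc(OCc2ccccc2)cc(OCc2ccccc2)c1I | intermediate
15 | arylpalladium(II) iodide from oxidative addition of 14 (Xantphos on Pd not drawn) | Cc1cc(OCc2ccccc2)cc(OCc2ccccc2)c1C(=O)O[C@H](C)CC(=O)O[C@H](C)Cc1cc(OCc2ccccc2)cc(OCc2ccccc2)c1[Pd]I | intermediate
16 | aroylpalladium(II) iodide from CO insertion into 15 (Xantphos on Pd not drawn) | Cc1cc(OCc2ccccc2)cc(OCc2ccccc2)c1C(=O)O[C@H](C)CC(=O)O[C@H](C)Cc1cc(OCc2ccccc2)cc(OCc2ccccc2)c1C(=O)[Pd]I | intermediate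
17 | hexa-O-benzyl hansforester A | Cc1cc(OCc2ccccc2)cc(OCc2ccccc2)c1C(=O)O[C@H](C)CC(=O)O[C@H](C)Cc1cc(OCc2ccccc2)cc(OCc2ccccc2)c1C(=O)O[C@H](C)CC(=O)O[C@H](C)Cc1cc(OCc2ccccc2)cc(OCc2ccccc2)c1 | intermediate
18 | hansforester A | Cc1cc(O)cc(O)c1C(=O)O[C@H](C)CC(=O)O[C@H](C)Cc1cc(O)cc(O)c1C(=O)O[C@H](C)CC(=O)O[C@H](C)Cc1cc(O)cc(O)c1 | target

**Step count and risks**

Total step count: 9. Longest linear sequence: 7 steps (1 → 2 → 3 → 4 → 7 → 8 → 9, starting from compound 1).

Steps most likely to fail:

Step 8. Acyl transfer from the doubly ortho-flanked aroylpalladium to a secondary hydroxyl may be slow enough for hydrodeiodination, catalyst decay or base-induced β-elimination of the acyloxy esters to compete. The fallback sets out from 14 and separates carbonylation from ester formation. Pd-catalysed hydroxycarbonylation of 14 (Pd(OAc)2, Xantphos, CO, H2O, iPr2NEt, dioxane, 70 °C) lets the small nucleophile water capture the acylpalladium and should give the central arenecarboxylic acid F1. F1 is converted under neutral conditions with 1-chloro-N,N,2-trimethylprop-1-en-1-amine (CH2Cl2, 0 °C) into the aroyl chloride F2. F2 acylates 8 (Et3N, DMAP, CH2Cl2) in the manner of step 7 and returns to the route at 17.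

Step 7. Acylation of the hindered secondary hydroxyl by the doubly ortho-substituted aroyl chloride may be so slow that amine-induced β-elimination to a crotonate wins. The fallback sets out from 8, before iodination, and avoids any acid chloride. Orcinol is benzylated (BnBr, K2CO3, DMF) to 3,5-bis(benzyloxy)toluene F3, which NIS should iodinate to 2,4-bis(benzyloxy)-1-iodo-6-methylbenzene F4. Pd-catalysed alkoxycarbonylation of F4 with 8 and CO under the conditions of step 8 should give the iodine-free diester F5. NIS iodination of F5 at its ester-free, more electron-rich terminal ring then returns to the route at 14.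

Step 3. Incomplete facial control in the ketone reduction, or ester exchange with the alcoholic solvent, would give a diastereomer mixture that is hard to separate because the two stereocentres are remote. The fallback sets out from 4 and takes the hydroxy acid from the chiral pool. Commercial methyl (R)-3-hydroxybutanoate is silylated (TBSCl, imidazole, DMF) to methyl (3R)-3-[(tert-butyldimethylsilyl)oxy]butanoate F6 and saponified (LiOH, THF/H2O) to (3R)-3-[(tert-butyldimethylsilyl)oxy]butanoic acid F7. Carbodiimide esterification of F7 with 4 (DCC, DMAP, CH2Cl2) should give the silyl ether F8, and desilylation (HF·pyridine, THF) returns to the route at 8.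

Further compounds
F1 | step 8 | 2-{(2R)-2-[((3R)-3-{[2,4-bis(benzyloxy)-6-methylbenzoyl]oxy}butanoyl)oxy]propyl}-4,6-bis(benzyloxy)benzoic acid | Cc1cc(OCc2ccccc2)cc(OCc2ccccc2)c1C(=O)O[C@H](C)CC(=O)O[C@H](C)Cc1cc(OCc2ccccc2)cc(OCc2ccccc2)c1C(=O)O
F2 | step 8 | acid chloride of F1 | Cc1cc(OCc2ccccc2)cc(OCc2ccccc2)c1C(=O)O[C@H](C)CC(=O)O[C@H](C)Cc1cc(OCc2ccccc2)cc(OCc2ccccc2)c1C(=O)Cl
F3 | step 7 | 3,5-bis(benzyloxy)toluene | Cc1cc(OCc2ccccc2)cc(OCc2ccccc2)c1
F4 | step 7 | 2,4-bis(benzyloxy)-1-iodo-6-methylbenzene | Cc1cc(OCc2ccccc2)cc(OCc2ccccc2)c1I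
F5 | step 7 | (2R)-1-[3,5-bis(benzyloxy)phenyl]propan-2-yl (3R)-3-{[2,4-bis(benzyloxy)-6-methylbenzoyl]oxy}butanoate | Cc1cc(OCc2ccccc2)cc(OCc2ccccc2)c1C(=O)O[C@H](C)CC(=O)O[C@H](C)Cc1cc(OCc2ccccc2)cc(OCc2ccccc2)c1
F6 | step 3 | methyl (3R)-3-[(tert-butyldimethylsilyl)oxy]butanoate | C[C@@H](O[Si](C)(C)C(C)(C)C)CC(=O)OC
F7 | step 3 | (3R)-3-[(tert-butyldimethylsilyl)oxy]butanoic acid | C[C@@H](O[Si](C)(C)C(C)(C)C)CC(=O)O
F8 | step 3 | (2R)-1-[3,5-bis(benzyloxy)phenyl]propan-2-yl (3R)-3-[(tert-butyldimethylsilyl)oxy]butanoate | C[C@@H](O[Si](C)(C)C(C)(C)C)CC(=O)O[C@H](C)Cc1cc(OCc2ccccc2)cc(OCc2ccccc2)c1
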